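Compound numbers are those of the steps and of the list after them. Ring B is numbered C1 (aryl-bearing), C2, C3, C4, C4a, C8a; ring A is the fused catechol, ring C the pendant one.

## Analysis of the target

Target 23 is a 1-aryl-1,2-dihydronaphthalene: ring A is a 6,7-dihydroxylated benzene ring fused to the partly saturated ring B, and ring C is a 3,4-dihydroxyphenyl group on C1. C2 carries a free carboxylic acid, C3 a carboxyl group esterified with the secondary hydroxyl of (S)-malic acid (20), and the C3=C4 double bond is conjugated with ring A and with this ester. There are three stereocentres: C1 (R) and C2 (S) are adjacent and trans, while the malate carbon (S) lies too far from C2 to steer the ring stereocentres or be steered by them. The sensitive sites are the two catechols (air oxidation, quinone methide chemistry), the malate ester (cleaved by base or eliminated to a fumarate) and the C2 hydrogen. That hydrogen is α to an acid and allylic to C3=C4, so base can epimerise C2, move the double bond to C2=C3 or open the way to aromatisation of ring B, each time with loss of stereochemical information. Three things make the synthesis hard: the neighbouring carboxyl groups on C2 and C3 must be told apart so that only C3 is esterified; C1 and C2 must be set trans and in one absolute sense without help from the malate; and the closing steps may use neither base nor hydrogenation. The feature on which the plan rests is that C1 and C4 are both benzylic carbons of ring A. Ring B is therefore the sum of an ortho-quinodimethane of ring A (C1, C8a, C4a, C4) and a C2–C3 unit at the fumarate oxidation level, and the vinylic C4–H marks the site of a former carbinol.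

## Retrosynthetic reasoning

The last operation is fixed first. The four phenols, the C2 acid and both malate acids of 23 are released together from 22, in which the catechols are isopropylidene ketals and the acids tert-butyl esters. No skeletal bond is cut; the gain is a final step that is purely acidic, so the C2 hydrogen, the malate ester and the C3=C4 bond are not exposed to base or hydrogen.

The acyl–oxygen bond of the C3 ester in 22 is cut next. It is the only bond between the two stereochemical domains, so its cleavage gives the core acid 19, which holds C1 and C2, and di-tert-butyl (S)-malate 21, one step from 20. The forward reaction has to acylate a hindered secondary alcohol with a conjugated, α-branched acid. It can only succeed cleanly if 19 has a single free carboxyl, which is why the C2 carboxyl travels as a tert-butyl ester from the beginning.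

The C3 acid of 19 is traced, through peroxy acid 18, to the acyl oxazolidinone 17. An imide and a tert-butyl ester differ sharply in their behaviour towards a peroxide nucleophile, so the C2/C3 differentiation is moved back into a building block and is never attempted on a diacid.

The C3=C4 bond of 17 is taken back, through mesylate 16, to the C4 carbinol 15 with hydrogen on C3. The hydroxyl is benzylic and β to the imide carbonyl, so this is a dehydration of the aldol-condensation type. It needs the C3 hydrogen trans to the C4 oxygen, it erases C3 and C4 as stereocentres, and it leaves C1 and C2 alone.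

In 15 the C1–C2 and C3–C4 bonds are cut together. They are chosen over C2–C3 or C1–C8a because both are benzylic to ring A, so the diene half is the hydroxy-ortho-quinodimethane 14, which light alone generates from aldehyde 7. The other half is the fumarate-level imide–ester 13, whose two carbonyl groups are already different. One step thus builds ring B, two C–C bonds and four stereocentres. The forward reaction has to meet three conditions:
- Regiochemistry: the imide carbon must end up on C3, next to the carbinol.
- Endo selectivity: the imide, not the ester, must sit under the diene.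
- Facial selectivity: one face of 13 must react.

The origin of the relative configuration should be stated precisely. The E geometry of 13 fixes only the trans relation of C2 and C3. The trans relation of C1 and C2 follows from two further facts: the aryl group of 14 points outward, and the imide is endo, which makes the ester exo.

Dienophile 13 is cut at the N–acyl bond into mono-tert-butyl fumarate 10 (activated as mixed anhydride 12) and oxazolidinone 11. Acid 10 is cut at its C=C bond into glyoxylic acid hydrate 8 and the stabilised ylide 9, a disconnection that delivers the E alkene and the free acid end in one operation.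

Aldehyde 7 is cut between ring A and the benzylic CH2 group. A benzylic zinc reagent made from 6 would be the obvious nucleophile, but such reagents add to aromatic aldehydes without a catalyst. The polarity is therefore arranged with boron on the formyl-bearing ring (4) and bromide 6 as electrophile, a pairing that tolerates the free aldehyde. Boronate 4 comes from bromide 3, and 3 from aldehyde 2 by bromination para to oxygen. Bromide 6 comes from 2 through alcohol 5, so both rings derive from one protected aldehyde 2, made from 1.

## Alternatives that were turned down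

Alternative 1: The target's C2–C3 bond is made together with a sacrificial bond between the two benzylic carbons C1 and C4. The precursor is diester A1, in which two protected caffeoyl units hang on a C2-symmetric chiral four-carbon diol (the enantiomer that leads to A2). Irradiation with violet light and a triplet sensitiser would join the two alkenes head to head and give A2, an all-trans cyclobutane inside a ten-membered dilactone. Later the phenols are freed, the C1–C4 bond is broken oxidatively (the cyclobutane acting as a masked bis-quinone methide), ring A attacks C1 to close ring B, the tether is removed and the malate attached.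
- For: both halves are the same cheap C6–C3 unit, which mirrors the dimeric make-up of 23. The chirality source is inexpensive, the light is visible, the sensitiser is catalytic and no stoichiometric metal is needed. On material cost and photon energy this plan is stronger than the chosen one.
- Against: A2 holds two hydrogens more than the core of 23, so an oxidation and the cleavage of a cyclobutane C–C bond must follow, and ordinary diaryl cyclobutane dicarboxylates offer no dependable model for that. Of the four stereocentres of A2 only C2 survives; C1 is made anew in the Friedel–Crafts closure under substrate control alone. The tether must enforce the all-trans dimer against the usually easier cis head-to-head mode. Once the tether is off, the two carboxyls are unmarked again and the problem of esterifying only C3 returns.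
- In its place the chosen route sets C1 and C2 in the bond-forming step and carries the C2/C3 distinction in 13 from the outset.

Alternative 2: The C4–C4a bond is cut. The precursor A3 is an open-chain succinate in which C1 bears two identical protected catechol rings, C2 a benzyl ester, and C3 a formyl group and an allyl ester. Strong acid would make the formyl carbon attack one of the two aryl groups, and dehydration would give A4 with the C3=C4 bond in place.
- For: no photochemistry, no stoichiometric metal, easy scale-up. The alkene arises in the ring closure itself, which saves the separate dehydration of the chosen route, and the two esters are orthogonal from the start. On operational simplicity this plan is stronger.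
- Against: C1 becomes a stereocentre only through the choice between two diastereotopic aryl groups, governed solely by the neighbouring C2 centre in an irreversible substitution. C2 must come from a separate enantioselective step and sits next to a fully enolised formyl ester carbon. Benzyl ethers and esters call for hydrogenolysis, which threatens the styrene-type C3=C4 bond, or for boron halides, which threaten the malate ester. After allyl removal the same late esterification is needed, so the endgame is no shorter.
- In its place the chosen route obtains the C1/C2 relation from a concerted cycloaddition with defined diene and dienophile geometry, has absolute control in the same step, and uses only acid-labile protecting groups.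

Alternative 3: The C2–C3 bond is cut. In precursor A5, ring A carries an aryl propiolate already esterified with 21 and, ortho to it, a side chain in which C1 (R, bearing ring C) is attached to a di-tert-butyl malonate carbon, the future C2. A triarylphosphine would add to the alkyne carbon C4, the malonate carbon would attack the α-carbon C3, and loss of the phosphine would give A6.
- For: the malate ester is present before the ring closes, so there is no imide hydrolysis and no late esterification of a hindered acid. Only C1 must be set beforehand, and catalytic asymmetric conjugate addition can do that. The key step is metal-free and catalytic. On endgame step economy this plan is stronger.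
- Against: the nucleophile is a tertiary malonate carbon flanked by a diarylmethine and must form a quaternary centre. β-Aryl ynoates are reluctant acceptors for phosphines. Above all, C2 of A6 is quaternary, so the C2 stereocentre of 23 would be created only afterwards, by decarboxylation. That means protonation of a dienol spanning C2, C3 and C4: protonation at C4 moves the alkene, and at C2 the cis/trans outcome rests on thermodynamic preference alone, on the unprotected polyphenol.
- In its place the chosen route fixes C2 through the alkene geometry of 13 during the cycloaddition and never makes it planar again.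

Key step: step 9

Assumption: the facial sense induced by the titanium TADDOLate in this cycloaddition cannot be derived safely from a model; the (4R,5R) ligand is written for the (1R,2S,3R,4R) adduct, and the (4S,5S) ligand, equally available, would be taken if the sense is the opposite.

## Route

Step 1
Reactants: 1 3,4-dihydroxybenzaldehyde
Product: 2 2,2-dimethyl-1,3-benzodioxole-5-carbaldehyde
Conditions: Me2C(OMe)2, TsOH·H2O (cat.), toluene, reflux, MeOH removed over 4 Å MS
Reagents that add atoms: 2,2-dimethoxypropane, COC(C)(C)OC
Why: Acid-catalysed ketal exchange on the catechol, driven by removal of methanol; any dimethyl acetal formed at the aldehyde is hydrolysed on aqueous work-up far faster than the aryl ketal.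

Step 2
Reactants: 2 2,2-dimethyl-1,3-benzodioxole-5-carbaldehyde
Product: 3 6-bromo-2,2-dimethyl-1,3-benzodioxole-5-carbaldehyde
Conditions: Br2, NaOAc, AcOH, 20 °C
Reagents that add atoms: bromine, BrBr
Why: Electrophilic aromatic bromination; C6, para to a ring oxygen and ortho to the formyl group, is the most activated free position, as in the bromination of piperonal and veratraldehyde, and NaOAc buffers HBr so that the ketal survives.

Step 3
Reactants: 3 6-bromo-2,2-dimethyl-1,3-benzodioxole-5-carbaldehyde
Product: 4 2,2-dimethyl-6-(4,4,5,5-tetramethyl-1,3,2-dioxaborolan-2-yl)-1,3-benzodioxole-5-carbaldehyde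
Conditions: B2pin2, PdCl2(dppf) (cat.), KOAc, 1,4-dioxane, 85 °C
Reagents that add atoms: bis(pinacolato)diboron, CC1(C)OB(OC1(C)C)B1OC(C)(C)C(C)(C)O1
Why: Miyaura borylation; ortho-formyl aryl bromides are standard substrates and the weak base KOAc does not promote coupling of the product with unreacted bromide.

Step 4
Reactants: 2 2,2-dimethyl-1,3-benzodioxole-5-carbaldehyde
Product: 5 (2,2-dimethyl-1,3-benzodioxol-5-yl)methanol
Conditions: NaBH4, MeOH, 0 °C
Reagents that add atoms: none
Why: Hydride reduction of an aromatic aldehyde; the ketal is inert to borohydride.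

Step 5
Reactants: 5 (2,2-dimethyl-1,3-benzodioxol-5-yl)methanol
Product: 6 5-(bromomethyl)-2,2-dimethyl-1,3-benzodioxole
Conditions: CBr4, PPh3, CH2Cl2, 0 °C
Reagents that add atoms: tetrabromomethane, BrC(Br)(Br)Br
Why: Appel bromination under neutral conditions, which spares the acid-labile ketal; the electron-rich benzylic bromide is labile and should be used at once after a short filtration.

Step 6
Reactants: 4 2,2-dimethyl-6-(4,4,5,5-tetramethyl-1,3,2-dioxaborolan-2-yl)-1,3-benzodioxole-5-carbaldehyde; 6 5-(bromomethyl)-2,2-dimethyl-1,3-benzodioxole
Product: 7 6-[(2,2-dimethyl-1,3-benzodioxol-5-yl)methyl]-2,2-dimethyl-1,3-benzodioxole-5-carbaldehyde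
Conditions: Pd(PPh3)4 (cat.), K2CO3, DME/H2O, 70 °C
Reagents that add atoms: none
Why: Suzuki–Miyaura coupling of a benzylic bromide with an arylboronic ester, the usual entry to 2-benzylbenzaldehydes; oxidative addition of the benzylic bromide to zerovalent palladium is fast, and the boron nucleophile leaves the free aldehyde untouched, which a benzylic zinc reagent would not.

Step 7
Reactants: 8 glyoxylic acid monohydrate; 9 tert-butyl (triphenylphosphoranylidene)acetate
Product: 10 (E)-4-tert-butoxy-4-oxobut-2-enoic acid (mono-tert-butyl fumarate)
Conditions: CH2Cl2, 0 → 20 °C; extraction into aq. NaHCO3, then acidification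
Reagents that add atoms: none
Why: Wittig olefination of the aldehyde carbon of glyoxylic acid with an ester-stabilised ylide, which is E-selective; the acidic product is separated from triphenylphosphine oxide by base extraction.

Step 8
Reactants: 10 (E)-4-tert-butoxy-4-oxobut-2-enoic acid; 11 1,3-oxazolidin-2-one
Product: 13 tert-butyl (E)-4-oxo-4-(2-oxo-1,3-oxazolidin-3-yl)but-2-enoate, via mixed pivalic anhydride 12 (not isolated)
Conditions: t-BuCOCl, Et3N, THF, −20 °C; then 11, LiCl, 20 °C
Reagents that add atoms: none
Why: N-Acylation of an oxazolidinone through a mixed pivalic anhydride under the LiCl/Et3N protocol; the nitrogen attacks the unhindered fumaroyl carbonyl and not the pivaloyl one, and the tert-butyl ester and the E alkene are not affected.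

Step 9
Reactants: 7 6-[(2,2-dimethyl-1,3-benzodioxol-5-yl)methyl]-2,2-dimethyl-1,3-benzodioxole-5-carbaldehyde; 13 tert-butyl (E)-4-oxo-4-(2-oxo-1,3-oxazolidin-3-yl)but-2-enoate
Product: 15 tert-butyl (1R,2S,3R,4R)-1-(2,2-dimethyl-1,3-benzodioxol-5-yl)-4-hydroxy-6,7-(isopropylidenedioxy)-3-[(2-oxo-1,3-oxazolidin-3-yl)carbonyl]-1,2,3,4-tetrahydronaphthalene-2-carboxylate, via (E,E)-hydroxy-ortho-quinodimethane 14 (not isolated)
Conditions: Ti(Oi-Pr)4 (1.2 equiv), (4R,5R)-TADDOL (1.3 equiv), toluene, 4 Å MS, 20 °C; then 13 (excess), hν 366 nm, degassed, 0–20 °C; aq. NaHCO3 work-up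
Reagents that add atoms: none
Why: Excitation of aldehyde 7 at 366 nm is followed by 1,5-hydrogen transfer from the doubly benzylic CH2 group to the carbonyl oxygen; the (Z)-dienol falls back to 7, whereas the long-lived (E)-dienol 14, with ring C turned outward for steric reasons, is taken up by titanium as its dienolate. The same titanium centre, made chiral by the TADDOLate, chelates the two imide carbonyls of 13, so diene and dienophile meet on one metal. The closest known reaction type is the photoenolisation/Diels–Alder reaction of 2-benzylbenzaldehydes with fumarates, together with its Ti(Oi-Pr)4/TADDOL-mediated enantioselective form for 2-alkylbenzaldehydes and chelating dienophiles. Ring B closes by an intermolecular concerted [4+2] cycloaddition, suprafacial on both partners, which forms C1–C2 and C3–C4. Regiochemistry: the nucleophilic terminus of the oxygenated diene is C1, remote from oxygen, and it bonds to the alkene carbon β to the chelated imide, so the imide carbon lands on C3 beside the carbinol and the ester on C2; the titanium bridge between dienolate oxygen and imide points the same way. Stereocentres: C4 follows from the E geometry of the dienol (hydroxyl outward), C1 from the outward aryl group, C3 from the endo position of the titanium-bound imide (cis to both outward groups), and C2 from the E geometry of 13 (trans to C3 and therefore trans to the C1 aryl group); the absolute sense comes from the TADDOLate. The step needs endo over exo addition, imide over ester binding and one face of 13, and all three rest on two-point binding; excess 13 and exclusion of oxygen keep 14 from electrocyclisation onto ring C and from peroxide formation.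

Step 10
Reactants: 15 tert-butyl (1R,2S,3R,4R)-1-(2,2-dimethyl-1,3-benzodioxol-5-yl)-4-hydroxy-6,7-(isopropylidenedioxy)-3-[(2-oxo-1,3-oxazolidin-3-yl)carbonyl]-1,2,3,4-tetrahydronaphthalene-2-carboxylate
Product: 17 tert-butyl (1R,2S)-1-(2,2-dimethyl-1,3-benzodioxol-5-yl)-6,7-(isopropylidenedioxy)-3-[(2-oxo-1,3-oxazolidin-3-yl)carbonyl]-1,2-dihydronaphthalene-2-carboxylate, via C4 mesylate 16 (not isolated)
Conditions: MsCl, Et3N, CH2Cl2, −10 °C; then DBU, 0 → 20 °C, under argon
Reagents that add atoms: none
Why: Mesylation of the benzylic alcohol, then base-induced β-elimination (E2 or E1cB): the C3 hydrogen is acidified by the imide and is trans to the leaving group, anti-periplanar in the half-chair that keeps the C1, C2 and C3 substituents equatorial, so only the C3=C4 alkene, conjugated with ring A and the imide, should form. C1 and C2 are not involved, and trans is expected to be the more stable arrangement should C2 equilibrate.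

Step 11
Reactants: 17 tert-butyl (1R,2S)-1-(2,2-dimethyl-1,3-benzodioxol-5-yl)-6,7-(isopropylidenedioxy)-3-[(2-oxo-1,3-oxazolidin-3-yl)carbonyl]-1,2-dihydronaphthalene-2-carboxylate
Product: 19 (1R,2S)-2-(tert-butoxycarbonyl)-1-(2,2-dimethyl-1,3-benzodioxol-5-yl)-6,7-(isopropylidenedioxy)-1,2-dihydronaphthalene-3-carboxylic acid, via peroxy acid 18 (not isolated)
Conditions: LiOH, H2O2, THF/H2O, 0 °C; then aq. Na2SO3; aq. HCl to pH 3 at 0 °C
Reagents that add atoms: hydrogen peroxide, OO
Why: Hydroperoxide cleavage of an N-acyl oxazolidinone; the small, α-effect nucleophile attacks the exocyclic carbonyl, the hindered tert-butyl ester is inert at 0 °C, and sulfite reduces the peroxy acid before acidification so that no electrophilic oxidant meets the electron-rich rings.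

Step 12
Reactants: 20 (S)-malic acid
Product: 21 di-tert-butyl (S)-malate
Conditions: t-BuOC(=Ni-Pr)NHi-Pr (excess), CH2Cl2, 20 °C
Reagents that add atoms: O-tert-butyl-N,N'-diisopropylisourea, CC(C)N=C(OC(C)(C)C)NC(C)C
Why: tert-Butyl esterification with an O-alkyl isourea: each carboxylic acid protonates the isourea and receives the tert-butyl group, while the secondary alcohol, which needs a copper catalyst to react, stays free; the stereocentre is not touched.

Step 13
Reactants: 19 (1R,2S)-2-(tert-butoxycarbonyl)-1-(2,2-dimethyl-1,3-benzodioxol-5-yl)-6,7-(isopropylidenedioxy)-1,2-dihydronaphthalene-3-carboxylic acid; 21 di-tert-butyl (S)-malate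
Product: 22 di-tert-butyl (S)-2-{[(1R,2S)-2-(tert-butoxycarbonyl)-1-(2,2-dimethyl-1,3-benzodioxol-5-yl)-6,7-(isopropylidenedioxy)-1,2-dihydronaphthalen-3-yl]carbonyloxy}succinate
Conditions: EDC·HCl, DMAP (cat.), CH2Cl2, 0 → 20 °C
Reagents that add atoms: none
Why: Steglich esterification; 19 has a single free carboxyl, so the malate can only go to C3, and the malate stereocentre is retained because only its O–H bond reacts. Acylation of this alcohol by cinnamic-type acids is established.

Step 14
Reactants: 22 di-tert-butyl (S)-2-{[(1R,2S)-2-(tert-butoxycarbonyl)-1-(2,2-dimethyl-1,3-benzodioxol-5-yl)-6,7-(isopropylidenedioxy)-1,2-dihydronaphthalen-3-yl]carbonyloxy}succinate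
Product: 23 (S)-2-{[(1R,2S)-2-carboxy-1-(3,4-dihydroxyphenyl)-6,7-dihydroxy-1,2-dihydronaphthalen-3-yl]carbonyloxy}succinic acid
Conditions: CF3CO2H/H2O (9:1), 0 → 20 °C, under argon
Reagents that add atoms: none
Why: Global acidolysis: the three tert-butyl esters cleave at the alkyl–oxygen bond and the two aryl ketals are hydrolysed. The secondary-alkyl malate ester, the C3=C4 bond and the three stereocentres are stable to acid, and the step uses no base and no hydrogenation.

## Compound list

1 | 3,4-dihydroxybenzaldehyde | O=Cc1ccc(O)c(O)c1 | starting material
2 | 2,2-dimethyl-1,3-benzodioxole-5-carbaldehyde | O=Cc1ccc2OC(C)(C)Oc2c1 | intermediate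
3 | 6-bromo-2,2-dimethyl-1,3-benzodioxole-5-carbaldehyde | O=Cc1cc2OC(C)(C)Oc2cc1Br | intermediate
4 | 2,2-dimethyl-6-(4,4,5,5-tetramethyl-1,3,2-dioxaborolan-2-yl)-1,3-benzodioxole-5-carbaldehyde | O=Cc1cc2OC(C)(C)Oc2cc1B1OC(C)(C)C(C)(C)O1 | intermediate
5 | (2,2-dimethyl-1,3-benzodioxol-5-yl)methanol | OCc1ccc2OC(C)(C)Oc2c1 | intermediate
6 | 5-(bromomethyl)-2,2-dimethyl-1,3-benzodioxole | BrCc1ccc2OC(C)(C)Oc2c1 | intermediate
7 | 6-[(2,2-dimethyl-1,3-benzodioxol-5-yl)methyl]-2,2-dimethyl-1,3-benzodioxole-5-carbaldehyde | O=Cc1cc2OC(C)(C)Oc2cc1Cc1ccc2OC(C)(C)Oc2c1 | intermediate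
8 | glyoxylic acid monohydrate (2,2-dihydroxyacetic acid) | OC(O)C(=O)O | starting material
9 | tert-butyl (triphenylphosphoranylidene)acetate | CC(C)(C)OC(=O)C=P(c1ccccc1)(c1ccccc1)c1ccccc1 | starting material
10 | (E)-4-tert-butoxy-4-oxobut-2-enoic acid | OC(=O)/C=C/C(=O)OC(C)(C)C | intermediate
11 | 1,3-oxazolidin-2-one | O=C1NCCO1 | starting material
12 | (E)-4-tert-butoxy-4-oxobut-2-enoic pivalic anhydride | CC(C)(C)C(=O)OC(=O)/C=C/C(=O)OC(C)(C)C | intermediate (not isolated)
13 | tert-butyl (E)-4-oxo-4-(2-oxo-1,3-oxazolidin-3-yl)but-2-enoate | O=C1OCCN1C(=O)/C=C/C(=O)OC(C)(C)C | intermediate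
14 | (E,E)-hydroxy-ortho-quinodimethane of 7: exocyclic (E)-hydroxymethylidene at the former formyl carbon, exocyclic (E)-arylmethylidene at the former CH2, both substituents outward | O/C=C1\C=C2OC(C)(C)OC2=C/C1=C\c1ccc2OC(C)(C)Oc2c1 | intermediate (not isolated)
15 | tert-butyl (1R,2S,3R,4R)-1-(2,2-dimethyl-1,3-benzodioxol-5-yl)-4-hydroxy-6,7-(isopropylidenedioxy)-3-[(2-oxo-1,3-oxazolidin-3-yl)carbonyl]-1,2,3,4-tetrahydronaphthalene-2-carboxylate | O[C@H]1c2cc3OC(C)(C)Oc3cc2[C@@H](c2ccc3OC(C)(C)Oc3c2)[C@H](C(=O)OC(C)(C)C)[C@H]1C(=O)N1CCOC1=O | intermediate
16 | C4 methanesulfonate of 15, (1R,2S,3R,4R) | CS(=O)(=O)O[C@H]1c2cc3OC(C)(C)Oc3cc2[C@@H](c2ccc3OC(C)(C)Oc3c2)[C@H](C(=O)OC(C)(C)C)[C@H]1C(=O)N1CCOC1=O | intermediate (not isolated)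
17 | tert-butyl (1R,2S)-1-(2,2-dimethyl-1,3-benzodioxol-5-yl)-6,7-(isopropylidenedioxy)-3-[(2-oxo-1,3-oxazolidin-3-yl)carbonyl]-1,2-dihydronaphthalene-2-carboxylate | O=C(C1=Cc2cc3OC(C)(C)Oc3cc2[C@@H](c2ccc3OC(C)(C)Oc3c2)[C@@H]1C(=O)OC(C)(C)C)N1CCOC1=O | intermediate
18 | (1R,2S)-2-(tert-butoxycarbonyl)-1-(2,2-dimethyl-1,3-benzodioxol-5-yl)-6,7-(isopropylidenedioxy)-1,2-dihydronaphthalene-3-carboperoxoic acid | OOC(=O)C1=Cc2cc3OC(C)(C)Oc3cc2[C@@H](c2ccc3OC(C)(C)Oc3c2)[C@@H]1C(=O)OC(C)(C)C | intermediate (not isolated)
19 | (1R,2S)-2-(tert-butoxycarbonyl)-1-(2,2-dimethyl-1,3-benzodioxol-5-yl)-6,7-(isopropylidenedioxy)-1,2-dihydronaphthalene-3-carboxylic acid | OC(=O)C1=Cc2cc3OC(C)(C)Oc3cc2[C@@H](c2ccc3OC(C)(C)Oc3c2)[C@@H]1C(=O)OC(C)(C)C | intermediate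
20 | (S)-malic acid | O=C(O)C[C@H](O)C(=O)O | starting material
21 | di-tert-butyl (S)-malate | CC(C)(C)OC(=O)C[C@H](O)C(=O)OC(C)(C)C | intermediate
22 | di-tert-butyl (S)-2-{[(1R,2S)-2-(tert-butoxycarbonyl)-1-(2,2-dimethyl-1,3-benzodioxol-5-yl)-6,7-(isopropylidenedioxy)-1,2-dihydronaphthalen-3-yl]carbonyloxy}succinate | CC(C)(C)OC(=O)C[C@H](OC(=O)C1=Cc2cc3OC(C)(C)Oc3cc2[C@@H](c2ccc3OC(C)(C)Oc3c2)[C@@H]1C(=O)OC(C)(C)C)C(=O)OC(C)(C)C | intermediate
23 | (S)-2-{[(1R,2S)-2-carboxy-1-(3,4-dihydroxyphenyl)-6,7-dihydroxy-1,2-dihydronaphthalen-3-yl]carbonyloxy}succinic acid | O=C(O)C[C@H](OC(=O)C1=Cc2cc(O)c(O)cc2[C@@H](c2ccc(O)c(O)c2)[C@@H]1C(=O)O)C(=O)O | target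

## Step count and least certain steps

Total: 14 steps. Longest linear sequence: 9 steps (steps 1, 2, 3, 6, 9, 10, 11, 13, 14; the branch through steps 4 and 5 is equally long).

Step 9 (key step). The likeliest failure is poor facial selectivity, because free dienol 14 can add to unbound 13 outside the chiral titanium complex. Light-induced E to Z isomerisation of 13 would erode the C2/C3 trans relation, and binding of the ester instead of the imide would erode regio- and endo selectivity. The fallback moves the control into the substrate. It sets out from 10: through mixed anhydride 12, 4-benzyl-1,3-oxazolidin-2-one F1 of the appropriate handedness is acylated to the chiral dienophile tert-butyl (E)-4-(4-benzyl-2-oxo-1,3-oxazolidin-3-yl)-4-oxobut-2-enoate F2. Irradiation of 7 with F2 and Ti(Oi-Pr)4 without chiral ligand should give the auxiliary-bearing adduct F3; in the chelated s-cis imide the diene adds anti to the benzyl group, so the choice of enantiomer sets the (2S,3R) sense needed, and diastereomers can be separated. Mesylation to the C4 mesylate F4 and elimination as in step 10 give the unsaturated imide F5. LiOH/H2O2 then returns the auxiliary and comes back to the route at 19 (through 18).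

Step 13. The likeliest failure is slow acyl transfer from the activated, α-branched conjugated acid to the hindered secondary alcohol, with rearrangement to the N-acylurea. While the acyl group is activated, DMAP may also deprotonate C2, with shift of the double bond or epimerisation. The fallback activates the alcohol instead of the acid. (R)-Malic acid F6 is converted with the same isourea into di-tert-butyl (R)-malate F7. The fallback sets out from 19: Mitsunobu reaction of 19 with F7 (PPh3, diisopropyl azodicarboxylate, THF, 0 °C) lets the carboxylate displace the activated hydroxyl with inversion and comes back to the route at 22.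

Step 11. The likeliest failures are attack at the ring carbonyl of the oxazolidinone, because the acyl group is hindered and conjugated, conjugate addition of hydroperoxide, and base-induced movement of the C3=C4 bond. The fallback is a two-stage acyl transfer through sulfur. It sets out from 17: LiSEt (from EtSH and n-BuLi, THF, 0 °C), a soft nucleophile known to cleave hindered acyl oxazolidinones at the exocyclic carbonyl, should give the S-ethyl thioester F8. Silver-assisted hydrolysis (AgNO3, 2,6-lutidine, THF/H2O) then comes back to the route at 19.

Step 10. The likeliest failures are ionisation of the para-oxygenated benzylic mesylate, with substitution or capture by the C2 ester, and over-reaction of the product with base: removal of the C2 hydrogen, migration of the double bond and aromatisation. The fallback removes the C4 oxygen by a different mechanism. It sets out from 15: Dess–Martin oxidation should give the C4 ketone F9, a β-keto imide that is largely enolised. Tf2O and i-Pr2NEt (CH2Cl2, −78 °C) convert it into the enol triflate F10, and palladium-catalysed formate reduction (Pd(OAc)2, PPh3, HCO2H, n-Bu3N, DMF, 60 °C) comes back to the route at 17.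

## Further compounds

F1 | step 9 | 4-benzyl-1,3-oxazolidin-2-one (one enantiomer; the auxiliary is drawn without its configuration throughout F1–F5) | O=C1NC(Cc2ccccc2)CO1
F2 | step 9 | tert-butyl (E)-4-(4-benzyl-2-oxo-1,3-oxazolidin-3-yl)-4-oxobut-2-enoate | O=C1OCC(Cc2ccccc2)N1C(=O)/C=C/C(=O)OC(C)(C)C
F3 | step 9 | tert-butyl (1R,2S,3R,4R)-3-[(4-benzyl-2-oxo-1,3-oxazolidin-3-yl)carbonyl]-1-(2,2-dimethyl-1,3-benzodioxol-5-yl)-4-hydroxy-6,7-(isopropylidenedioxy)-1,2,3,4-tetrahydronaphthalene-2-carboxylate | O[C@H]1c2cc3OC(C)(C)Oc3cc2[C@@H](c2ccc3OC(C)(C)Oc3c2)[C@H](C(=O)OC(C)(C)C)[C@H]1C(=O)N1C(Cc2ccccc2)COC1=O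
F4 | step 9 | C4 methanesulfonate of F3 | CS(=O)(=O)O[C@H]1c2cc3OC(C)(C)Oc3cc2[C@@H](c2ccc3OC(C)(C)Oc3c2)[C@H](C(=O)OC(C)(C)C)[C@H]1C(=O)N1C(Cc2ccccc2)COC1=O
F5 | step 9 | tert-butyl (1R,2S)-3-[(4-benzyl-2-oxo-1,3-oxazolidin-3-yl)carbonyl]-1-(2,2-dimethyl-1,3-benzodioxol-5-yl)-6,7-(isopropylidenedioxy)-1,2-dihydronaphthalene-2-carboxylate | O=C(C1=Cc2cc3OC(C)(C)Oc3cc2[C@@H](c2ccc3OC(C)(C)Oc3c2)[C@@H]1C(=O)OC(C)(C)C)N1C(Cc2ccccc2)COC1=O
F6 | step 13 | (R)-malic acid | O=C(O)C[C@@H](O)C(=O)O
F7 | step 13 | di-tert-butyl (R)-malate | CC(C)(C)OC(=O)C[C@@H](O)C(=O)OC(C)(C)C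
F8 | step 11 | S-ethyl (1R,2S)-2-(tert-butoxycarbonyl)-1-(2,2-dimethyl-1,3-benzodioxol-5-yl)-6,7-(isopropylidenedioxy)-1,2-dihydronaphthalene-3-carbothioate | CCSC(=O)C1=Cc2cc3OC(C)(C)Oc3cc2[C@@H](c2ccc3OC(C)(C)Oc3c2)[C@@H]1C(=O)OC(C)(C)C
F9 | step 10 | tert-butyl (1R,2S,3R)-1-(2,2-dimethyl-1,3-benzodioxol-5-yl)-6,7-(isopropylidenedioxy)-4-oxo-3-[(2-oxo-1,3-oxazolidin-3-yl)carbonyl]-1,2,3,4-tetrahydronaphthalene-2-carboxylate (C3 epimerisable, largely enolised) | O=C1c2cc3OC(C)(C)Oc3cc2[C@@H](c2ccc3OC(C)(C)Oc3c2)[C@H](C(=O)OC(C)(C)C)[C@H]1C(=O)N1CCOC1=O
F10 | step 10 | tert-butyl (1R,2S)-1-(2,2-dimethyl-1,3-benzodioxol-5-yl)-6,7-(isopropylidenedioxy)-3-[(2-oxo-1,3-oxazolidin-3-yl)carbonyl]-4-(trifluoromethanesulfonyloxy)-1,2-dihydronaphthalene-2-carboxylate | O=C(C1=C(OS(=O)(=O)C(F)(F)F)c2cc3OC(C)(C)Oc3cc2[C@@H](c2ccc3OC(C)(C)Oc3c2)[C@@H]1C(=O)OC(C)(C)C)N1CCOC1=O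
A1 | alternative 1 | 1,4-bis-O-[(E)-3-(2,2-dimethyl-1,3-benzodioxol-5-yl)acryloyl]-2,3-O-isopropylidenethreitol (one enantiomer; the hand of the tether is not shown here or in A2) | CC1(C)Oc2ccc(/C=C/C(=O)OCC3OC(C)(C)OC3COC(=O)/C=C/c3ccc4OC(C)(C)Oc4c3)cc2O1
A2 | alternative 1 | all-trans head-to-head cyclobutane dimer of A1, 1,2-diaryl-3,4-dicarboxylate bridged by the threitol acetonide as a ten-membered dilactone | CC1(C)Oc2ccc(cc2O1)[C@H]1[C@H](C(=O)OCC3OC(C)(C)OC3COC2=O)[C@@H]2[C@@H]1c1ccc2OC(C)(C)Oc2c1
A3 | alternative 2 | 1-allyl 4-benzyl (3S)-3-{bis[3,4-bis(benzyloxy)phenyl]methyl}-2-formylsuccinate (formyl-bearing carbon enolisable, configuration not defined) | C=CCOC(=O)C(C=O)[C@@H](C(=O)OCc1ccccc1)C(c1ccc(OCc2ccccc2)c(OCc2ccccc2)c1)c1ccc(OCc2ccccc2)c(OCc2ccccc2)c1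
A4 | alternative 2 | 3-allyl 2-benzyl (1R,2S)-6,7-bis(benzyloxy)-1-[3,4-bis(benzyloxy)phenyl]-1,2-dihydronaphthalene-2,3-dicarboxylate | C=CCOC(=O)C1=Cc2cc(OCc3ccccc3)c(OCc3ccccc3)cc2[C@@H](c2ccc(OCc3ccccc3)c(OCc3ccccc3)c2)[C@@H]1C(=O)OCc1ccccc1
A5 | alternative 3 | aryl propiolate of di-tert-butyl (S)-malate in which ring A (as acetonide) carries, ortho to the alkyne, the (R)-configured CH(2,2-dimethyl-1,3-benzodioxol-5-yl)–CH(CO2t-Bu)2 side chain | CC(C)(C)OC(=O)C[C@H](OC(=O)C#Cc1cc2OC(C)(C)Oc2cc1[C@@H](c1ccc2OC(C)(C)Oc2c1)C(C(=O)OC(C)(C)C)C(=O)OC(C)(C)C)C(=O)OC(C)(C)C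
A6 | alternative 3 | (1R)-1-(2,2-dimethyl-1,3-benzodioxol-5-yl)-6,7-(isopropylidenedioxy)-1,2-dihydronaphthalene-2,2,3-tricarboxylate, 2,2-di-tert-butyl ester, C3 ester of di-tert-butyl (S)-malate | CC(C)(C)OC(=O)C[C@H](OC(=O)C1=Cc2cc3OC(C)(C)Oc3cc2[C@@H](c2ccc3OC(C)(C)Oc3c2)C1(C(=O)OC(C)(C)C)C(=O)OC(C)(C)C)C(=O)OC(C)(C)C
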